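The runs were generated by integration on assumed constants.

A flask charged with 0.950 equiv of reagent per substrate cannot turn the whole of its substrate into target, if each target costs one reagent. That impossibility opened the meeting.

| flask | substrate | reagent | capture agent | remark | time |
|---|---|---|---|---|---|
| amber | 0.032 M | 0.95 equiv | 5 mM | run made earlier |  |
| violet | 0.49 M | 0.95 equiv | 5 mM | run made earlier |  |
| epsilon | 0.50 M | 0.950 equiv | 5.00 mM |  | 1.0 h |
| gamma | 0.15 M | 0.950 equiv | 5.00 mM |  | 1.0 h |
| delta | 0.060 M | 0.950 equiv | 5.00 mM |  | 1.0 h |
| beta | 0.25 M | 0.950 equiv | 5.00 mM |  | 1.0 h |
| zeta | 0.80 M | 0.950 equiv | 5.00 mM |  | 1.0 h |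

| run | time / min | target / % |
|---|---|---|
| amber | 12.0 | 7 |
| amber | 25.0 | 10 |
| amber | 40.0 | 15 |
| amber | 50.0 | 22 |
| amber | 60.0 | 25 |
| violet | 12.0 | 21 |
| violet | 25.0 | 49 |
| violet | 40.0 | 65 |
| violet | 50.0 | 75 |
| violet | 60.0 | 81 |

(scatter of a reading: 2 percentage points)

- the flasks put in order of amount of target, in percent of the substrate charged, best first, at 1.0 h (epsilon / gamma / delta / beta / zeta)
- the amount of target, in percent of the substrate charged of the flask you put first, at 1.0 h
- the amount of target, in percent of the substrate charged of the flask you put last, at 1.0 h

The chair read out the runs. Amber gave 25% at 60.0 min, and violet gave 81% at the same time. The first member said the reagent is the limiting reagent against the substrate, so target stops at 95.0% of the substrate.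

The second member sent that answer round once more. She supposed that each capture agent holds back one unit of substrate and reagent from the target. The capture agent's share of the substrate then comes off the ceiling. She called what remains the room for target: reagent equivalents minus capture agent over substrate. In delta the share is 8.33%, so the room is 86.7%. In zeta the room is 94.4%. She therefore put zeta first and delta last.

The chair objected on two counts. Room counts the whole capture agent as spent, and it is not a yield at 1.0 h. And zeta and epsilon differ in room by 0.38 percentage points, against a scatter of 2 points.

The forecast was then entered: zeta > epsilon > beta > gamma > delta, with 85% for zeta and 36% for delta. These numbers are its own, since the room gives none at that time. Of zeta it said “Its lead over epsilon is uncertain”.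

The flasks give zeta > epsilon > beta > gamma > delta, with zeta at 84.4% and delta at 40.0%, so the forecast stands. In delta, trapped intermediate stands at 7.44% at 1.00 h, against a share of 8.33%, and 11% of the capture agent's own charge is still free. Left until 10.0 h, delta holds 82.5% target, under its room of 86.7%. With the other amounts and the time held, the target in zeta has moved by 5 points with reagent at 0.876 equiv or 1.06 equiv.

    substrate + reagent → open intermediate (k = 0.00690 M⁻¹ s⁻¹)
    open intermediate → target (k = 8.60 × 10⁻⁴ s⁻¹)
    open intermediate + capture agent → trapped intermediate (k = 0.0800 M⁻¹ s⁻¹)

Take a neighbour of delta charged with 0.380 equiv of reagent. Its room is 29.7%. That neighbour gives 17.3% target at 1.00 h, inside the room, with 73% of its substrate still there.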